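**Retrosynthetic overview**

- The target is epiguibourtinidol-(4β→8)-epicatechin. The last step is one hydrogenolysis that removes seven benzyl ethers and a bromine at C5. Before that, the C4–C8 interflavan bond is made from a C4 cation of the upper unit and C8 of tetra-O-benzyl-epicatechin, whose rings D, F and E are bought intact.
- Ring C of the upper unit is cut at O1–C8a and C4a–C4. A 5-(benzyloxy)-3-bromobenzyne (ring A) is taken up between the C2 oxygen and the C4 aldehyde carbon of an acyclic syn-aldol fragment that already carries ring B and the C2/C3 stereocenters.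
- Enabling feature: ring A is joined to ring C only through its two adjacent carbons, C8a (to O1) and C4a (to C4). O1 and C4 are 1,3-related on the C2–C3–C4 chain. C5, beside C4a, bears only hydrogen, so a removable bromine can sit there and steer the aryne addition.
- The aldol fragment comes from an Evans syn glycolate aldol. Ring order: rings A and B are purchased arenes, ring C is the only ring built (step 8), and the lower unit arrives complete.

Key step: step 8

Assumption: the SMILES is read as upper unit 2,3-cis-3,4-trans (2R,3R,4R) and lower unit (2R,3R). C4 of compound 19 is carried as an epimer mixture because that center is ionised in step 10.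

**Route**

Step 1
Reactants: 1 4-(benzyloxy)phenol
Product: 2 4-(benzyloxy)-2,6-dibromophenol
Conditions: NBS (2.05 equiv), i-Pr2NH (0.1 equiv), CH2Cl2, 0 °C to rt
Reagents that add atoms: N-bromosuccinimide O=C1CCC(=O)N1Br
Why: Amine-catalysed ortho-selective electrophilic bromination of a phenol; the para position is blocked and the free OH outranks the benzyl ether as director, so both ortho positions should be brominated.

Step 2
Reactants: 2 4-(benzyloxy)-2,6-dibromophenol
Product: 5 4-(benzyloxy)-2-bromo-6-(trimethylsilyl)phenyl trifluoromethanesulfonate, via silyl ether 3 (not isolated), via lithium phenolate 4 (not isolated)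
Conditions: (Me3Si)2NH, THF, 65 °C, evaporate; n-BuLi (1.05 equiv), THF, −78 °C to rt; Tf2O, −78 to 0 °C
Reagents that add atoms: hexamethyldisilazane C[Si](C)(C)N[Si](C)(C)C; trifluoromethanesulfonic anhydride O=S(=O)(OS(=O)(=O)C(F)(F)F)C(F)(F)F
Why: Standard one-pot route to ortho-silylaryl triflate aryne precursors: O-silylation, bromine–lithium exchange at one of two equivalent C–Br bonds, retro-Brook O-to-C silyl shift and O-triflation; one equivalent of n-BuLi at −78 °C should leave the second bromine in place.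

Step 3
Reactants: 6 (S)-4-benzyloxazolidin-2-one; 7 (benzyloxy)acetyl chloride
Product: 9 (S)-4-benzyl-3-[(benzyloxy)acetyl]oxazolidin-2-one, via lithium oxazolidinide 8 (not isolated)
Conditions: n-BuLi, THF, −78 °C; then 7, −78 to 0 °C
Reagents that add atoms: none
Why: N-acylation of a lithiated oxazolidinone with an acid chloride; no stereocenter is touched.

Step 4
Reactants: 9 (S)-4-benzyl-3-[(benzyloxy)acetyl]oxazolidin-2-one; 10 4-(benzyloxy)benzaldehyde
Product: 12 (S)-4-benzyl-3-[(2S,3R)-2-(benzyloxy)-3-[4-(benzyloxy)phenyl]-3-hydroxypropanoyl]oxazolidin-2-one, via boron enolate 11 (not isolated)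
Conditions: Bu2BOTf, Et3N, CH2Cl2, −78 to 0 °C; 10, −78 to 0 °C; pH 7 buffer, MeOH, H2O2, 0 °C
Reagents that add atoms: none
Why: Evans syn-aldol; the Z-boron enolate reacts through a Zimmerman–Traxler chair on the face away from the auxiliary benzyl group, setting chain C2 (S) and C3 (R), the future C3 and C2 of the upper unit, in the syn relationship that becomes 2,3-cis.

Step 5
Reactants: 12 aldol adduct
Product: 13 (2S,3R)-2-(benzyloxy)-3-[4-(benzyloxy)phenyl]-3-hydroxy-N-methoxy-N-methylpropanamide
Conditions: MeONHMe·HCl, AlMe3, CH2Cl2, −20 to 0 °C; then 1 M HCl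
Reagents that add atoms: N,O-dimethylhydroxylamine hydrochloride CNOC.Cl
Why: Aluminium amide transamination of a β-hydroxy imide to the Weinreb amide; the free β-hydroxyl directs attack to the exocyclic carbonyl, and the auxiliary is released without touching the stereocenters.

Step 6
Reactants: 13 Weinreb amide
Product: 14 (2S,3R)-2-(benzyloxy)-3-[4-(benzyloxy)phenyl]-N-methoxy-N-methyl-3-[(trimethylsilyl)oxy]propanamide
Conditions: Me3SiCl, imidazole, CH2Cl2, 0 °C
Reagents that add atoms: chlorotrimethylsilane C[Si](C)(C)Cl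
Why: Silylation of the secondary alcohol; the TMS group is chosen because it serves in step 8 as the fluoride-labile mask of the nucleophilic oxygen.

Step 7
Reactants: 14 silylated Weinreb amide
Product: 15 (2S,3R)-2-(benzyloxy)-3-[4-(benzyloxy)phenyl]-3-[(trimethylsilyl)oxy]propanal
Conditions: i-Bu2AlH, THF, −78 °C; aq. potassium sodium tartrate, 0 °C; used without chromatography
Reagents that add atoms: none
Why: Weinreb amide reduction, which should stop at the aldehyde; −78 °C and a neutral tartrate work-up should keep the α-alkoxy stereocenter and the TMS ether intact.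

Step 8
Reactants: 15 (2S,3R)-2-(benzyloxy)-3-[4-(benzyloxy)phenyl]-3-[(trimethylsilyl)oxy]propanal; 5 4-(benzyloxy)-2-bromo-6-(trimethylsilyl)phenyl trifluoromethanesulfonate
Product: 19 (2R,3R)-3,7-bis(benzyloxy)-2-[4-(benzyloxy)phenyl]-5-bromochroman-4-ol (2,3-cis; C4 epimers), via potassium alkoxide 16 (not isolated), via aryne 17 (not isolated), via aryl anion 18 (not isolated)
Conditions: KF (3 equiv), 18-crown-6 (3 equiv), THF, 0 °C to rt, slow joint addition of 15 and 5 (1.3 equiv); then AcOH
Reagents that add atoms: none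
Why: Proposed new method: fluoride removes both silyl groups, so alkoxide 16 and aryne 17 meet with no O–H in the medium; the alkoxide oxygen adds to the aryne carbon remote from bromine (O1–C8a), and the aryl carbanion 18, now ortho to bromine, closes ring C by 6-exo-trig addition to the aldehyde carbon (C4a–C4). The closest known reaction type is the annulation of arynes with ortho-hydroxyaryl aldehydes, ketones and esters (phenoxide arylation, then intramolecular carbonyl capture of the aryl anion, giving xanthydrols and xanthones), extended here from a phenoxide to an aliphatic β-alkoxide and an enolisable aldehyde. Regiochemistry rests on the bromine beside the triple bond: its inductive pull distorts the aryne so that the distal carbon is the more linear and electrophilic one and the developing charge lands next to C–Br, which should outweigh the weak opposite bias of the remote benzyloxy group, and sterics act in the same sense. C2 and C3 are not touched (the C2–O bond is kept because that oxygen is the nucleophile), so the syn-aldol pattern becomes 2,3-cis; the new C4 carbinol center is under no useful control and is expected as an epimer mixture, which is harmless because C4 is ionised in step 10. The step needs cyclisation to beat protonation of 18, loss of bromide from 18, and retro-aldol or α-epimerisation of 16; an aprotic medium, a six-membered closure onto an aldehyde, and low stationary concentrations of both partners at 0 °C are meant to secure this.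

Step 9
Reactants: 20 (−)-epicatechin
Product: 21 (2R,3R)-5,7-bis(benzyloxy)-2-[3,4-bis(benzyloxy)phenyl]chroman-3-ol
Conditions: BnBr (4.4 equiv), K2CO3, DMF, 0 °C to rt, argon
Reagents that add atoms: benzyl bromide BrCc1ccccc1
Why: Williamson etherification selective for the four phenols over the secondary 3-OH under carbonate; low temperature should limit C-benzylation and C2 epimerisation.

Step 10
Reactants: 19 (2R,3R)-3,7-bis(benzyloxy)-2-[4-(benzyloxy)phenyl]-5-bromochroman-4-ol; 21 tetra-O-benzyl-epicatechin (4 equiv)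
Product: 23 (2R,3R,4S)-3,7-bis(benzyloxy)-2-[4-(benzyloxy)phenyl]-5-bromo-4-[(2R,3R)-5,7-bis(benzyloxy)-2-[3,4-bis(benzyloxy)phenyl]-3-hydroxychroman-8-yl]chromane (2,3-cis-3,4-trans), via benzylic cation 22 (not isolated)
Conditions: Me3SiOTf (0.2 equiv), 4 Å molecular sieves, CH2Cl2, −78 to −30 °C; Et3N quench
Reagents that add atoms: none
Why: Acid-promoted Friedel–Crafts-type condensation of a flavan-3,4-diol derivative with a flavan-3-ol, with loss of the C4 hydroxyl as water that the sieves take up; both C4 epimers give the same 7-alkoxy-stabilised cation 22, C8 of 21 attacks the face anti to the pseudoaxial 3-OBn and the 2-aryl group to set 3,4-trans, and excess 21 suppresses oligomerisation (the 4S label reflects the bromine in the priority order; the geometry is that of the 4R target).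

Step 11
Reactants: 23 heptabenzyl bromo dimer
Product: 24 (2R,3R,4R)-2-(4-hydroxyphenyl)-4-[(2R,3R)-2-(3,4-dihydroxyphenyl)-3,5,7-trihydroxychroman-8-yl]chromane-3,7-diol
Conditions: H2 (1 atm), Pd(OH)2/C, NaOAc (1.5 equiv), THF/MeOH/H2O, rt
Reagents that add atoms: none
Why: Heterogeneous hydrogenolysis should cleave the seven benzyl ethers and the aryl C–Br bond in one operation, with NaOAc buffering the HBr; no stereocenter is affected.

**Compound list**

1 | 4-(benzyloxy)phenol | Oc1ccc(OCc2ccccc2)cc1 | starting material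
2 | 4-(benzyloxy)-2,6-dibromophenol | Oc1c(Br)cc(OCc2ccccc2)cc1Br | intermediate
3 | [4-(benzyloxy)-2,6-dibromophenoxy]trimethylsilane | C[Si](C)(C)Oc1c(Br)cc(OCc2ccccc2)cc1Br | intermediate (not isolated)
4 | lithium 4-(benzyloxy)-2-bromo-6-(trimethylsilyl)phenolate | [Li+].[O-]c1c(Br)cc(OCc2ccccc2)cc1[Si](C)(C)C | intermediate (not isolated)
5 | 4-(benzyloxy)-2-bromo-6-(trimethylsilyl)phenyl trifluoromethanesulfonate | FC(F)(F)S(=O)(=O)Oc1c(Br)cc(OCc2ccccc2)cc1[Si](C)(C)C | intermediate
6 | (S)-4-benzyloxazolidin-2-one | O=C1OC[C@H](Cc2ccccc2)N1 | starting material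
7 | (benzyloxy)acetyl chloride | O=C(Cl)COCc1ccccc1 | starting material
8 | lithium (S)-4-benzyl-2-oxooxazolidin-3-ide | [Li+].O=C1OC[C@H](Cc2ccccc2)[N-]1 | intermediate (not isolated)
9 | (S)-4-benzyl-3-[(benzyloxy)acetyl]oxazolidin-2-one | O=C1OC[C@H](Cc2ccccc2)N1C(=O)COCc1ccccc1 | intermediate
10 | 4-(benzyloxy)benzaldehyde | O=Cc1ccc(OCc2ccccc2)cc1 | starting material
11 | (Z)-dibutylboron enolate of 9 | CCCCB(CCCC)O/C(=C\OCc1ccccc1)N1C(=O)OC[C@@H]1Cc1ccccc1 | intermediate (not isolated)
12 | (S)-4-benzyl-3-[(2S,3R)-2-(benzyloxy)-3-[4-(benzyloxy)phenyl]-3-hydroxypropanoyl]oxazolidin-2-one | O=C1OC[C@H](Cc2ccccc2)N1C(=O)[C@@H](OCc1ccccc1)[C@H](O)c1ccc(OCc2ccccc2)cc1 | intermediate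
13 | (2S,3R)-2-(benzyloxy)-3-[4-(benzyloxy)phenyl]-3-hydroxy-N-methoxy-N-methylpropanamide | CON(C)C(=O)[C@@H](OCc1ccccc1)[C@H](O)c1ccc(OCc2ccccc2)cc1 | intermediate
14 | (2S,3R)-2-(benzyloxy)-3-[4-(benzyloxy)phenyl]-N-methoxy-N-methyl-3-[(trimethylsilyl)oxy]propanamide | CON(C)C(=O)[C@@H](OCc1ccccc1)[C@H](O[Si](C)(C)C)c1ccc(OCc2ccccc2)cc1 | intermediate
15 | (2S,3R)-2-(benzyloxy)-3-[4-(benzyloxy)phenyl]-3-[(trimethylsilyl)oxy]propanal | O=C[C@@H](OCc1ccccc1)[C@H](O[Si](C)(C)C)c1ccc(OCc2ccccc2)cc1 | intermediate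
16 | potassium (1R,2S)-2-(benzyloxy)-1-[4-(benzyloxy)phenyl]-3-oxopropan-1-olate | [K+].O=C[C@@H](OCc1ccccc1)[C@H]([O-])c1ccc(OCc2ccccc2)cc1 | intermediate (not isolated)
17 | 5-(benzyloxy)-3-bromobenzyne (5-(benzyloxy)-3-bromo-1,2-didehydrobenzene) | BrC1=CC(OCc2ccccc2)=CC#C1 | intermediate (not isolated)
18 | potassium 4-(benzyloxy)-2-bromo-6-{[(1R,2S)-2-(benzyloxy)-1-[4-(benzyloxy)phenyl]-3-oxopropyl]oxy}benzenide | [K+].O=C[C@@H](OCc1ccccc1)[C@H](Oc1cc(OCc2ccccc2)cc(Br)[c-]1)c1ccc(OCc2ccccc2)cc1 | intermediate (not isolated)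
19 | (2R,3R)-3,7-bis(benzyloxy)-2-[4-(benzyloxy)phenyl]-5-bromochroman-4-ol (2,3-cis; C4 epimers) | C(c1ccccc1)Oc1ccc([C@H]2Oc3cc(OCc4ccccc4)cc(Br)c3C(O)[C@H]2OCc2ccccc2)cc1 | intermediate
20 | (−)-epicatechin, (2R,3R)-2-(3,4-dihydroxyphenyl)chromane-3,5,7-triol | O[C@@H]1Cc2c(O)cc(O)cc2O[C@@H]1c1ccc(O)c(O)c1 | starting material
21 | (2R,3R)-5,7-bis(benzyloxy)-2-[3,4-bis(benzyloxy)phenyl]chroman-3-ol | O[C@@H]1Cc2c(OCc3ccccc3)cc(OCc3ccccc3)cc2O[C@@H]1c1ccc(OCc2ccccc2)c(OCc2ccccc2)c1 | intermediate
22 | (2R,3R)-3,7-bis(benzyloxy)-2-[4-(benzyloxy)phenyl]-5-bromochroman-4-ylium trifluoromethanesulfonate | C(c1ccccc1)Oc1ccc([C@H]2Oc3cc(OCc4ccccc4)cc(Br)c3[CH+][C@H]2OCc2ccccc2)cc1.[O-]S(=O)(=O)C(F)(F)F | intermediate (not isolated)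
23 | (2R,3R,4S)-3,7-bis(benzyloxy)-2-[4-(benzyloxy)phenyl]-5-bromo-4-[(2R,3R)-5,7-bis(benzyloxy)-2-[3,4-bis(benzyloxy)phenyl]-3-hydroxychroman-8-yl]chromane | C(c1ccccc1)Oc1ccc([C@H]2Oc3cc(OCc4ccccc4)cc(Br)c3[C@H](c3c(OCc4ccccc4)cc(OCc4ccccc4)c4c3O[C@H](c3ccc(OCc5ccccc5)c(OCc5ccccc5)c3)[C@H](O)C4)[C@H]2OCc2ccccc2)cc1 | intermediate
24 | (2R,3R,4R)-2-(4-hydroxyphenyl)-4-[(2R,3R)-2-(3,4-dihydroxyphenyl)-3,5,7-trihydroxychroman-8-yl]chromane-3,7-diol | Oc1ccc([C@H]2Oc3cc(O)ccc3[C@H](c3c(O)cc(O)c4c3O[C@H](c3ccc(O)c(O)c3)[C@H](O)C4)[C@H]2O)cc1 | target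

**Step count and risks**

Total steps: 11. Longest linear sequence: 8 steps (3, 4, 5, 6, 7, 8, 10, 11).

Steps most likely to fail:

1. Step 8 (proposed new method). Possible failures: the alkoxide 16 undergoes retro-aldol cleavage or α-epimerisation before it is arylated; the aryl anion 18 is protonated or expels bromide instead of cyclising; the product alkoxide is arylated by a second aryne. The fallback uses known chemistry, sets out from 15 and returns at 19. Commercial 1-(benzyloxy)-3,5-dibromobenzene is deprotonated between its two bromines with LiN(i-Pr)2 in THF at −78 °C to give 4-(benzyloxy)-2,6-dibromophenyllithium F1. F1 adds to aldehyde 15 at −78 °C (AcOH quench) to give (2R,3R)-2-(benzyloxy)-3-[4-(benzyloxy)phenyl]-1-[4-(benzyloxy)-2,6-dibromophenyl]-3-[(trimethylsilyl)oxy]propan-1-ol F2 (C1 epimers). Brief K2CO3 in MeOH at 0 °C removes the TMS group to give (2S,3R)-2-(benzyloxy)-3-[4-(benzyloxy)phenyl]-1-[4-(benzyloxy)-2,6-dibromophenyl]propane-1,3-diol F3. An intramolecular Ullmann etherification (CuI, 1,10-phenanthroline, Cs2CO3, toluene, 110 °C) of the C3 hydroxyl onto either of the two equivalent ortho C–Br bonds then closes ring C and gives 19, with the surviving bromine at C5 as in the main route.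

2. Step 10. Ionisation of the C4 hydroxyl on the bromine-bearing, 5-deoxy ring A may be slow under acid, so that self-condensation of 19, attack at C6 of 21, or further reaction of the product at C6 of its lower unit compete. The fallback sets out from 19 and returns at 23. Compound 19 is thiolysed with benzyl mercaptan and catalytic Me3SiOTf (CH2Cl2, −40 °C), where the small, soft thiol in excess should intercept cation 22 cleanly, to give (2R,3S)-4-(benzylsulfanyl)-3,7-bis(benzyloxy)-2-[4-(benzyloxy)phenyl]-5-bromochromane F4. This purified donor is then activated under non-acidic, thiophilic conditions with AgBF4 in THF at 0 °C in the presence of 21, releasing the cation gradually and giving 23.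

3. Step 11. Bromide released on the catalyst may stall debenzylation at partly protected stages, and long exposure may erode the polyphenol. The fallback sets out from 23 and returns at 24. The C5–Br bond is first cleaved on its own by radical chain reduction (Bu3SnH, catalytic azobisisobutyronitrile, toluene, 80 °C) to give (2R,3R,4R)-3,7-bis(benzyloxy)-2-[4-(benzyloxy)phenyl]-4-[(2R,3R)-5,7-bis(benzyloxy)-2-[3,4-bis(benzyloxy)phenyl]-3-hydroxychroman-8-yl]chromane F5. F5 is purified and debenzylated by halide-free hydrogenolysis (H2, Pd(OH)2/C, THF/MeOH/H2O, rt) to 24.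

**Further compounds**

F1 | step 8 | 4-(benzyloxy)-2,6-dibromophenyllithium | [Li]c1c(Br)cc(OCc2ccccc2)cc1Br
F2 | step 8 | (2R,3R)-2-(benzyloxy)-3-[4-(benzyloxy)phenyl]-1-[4-(benzyloxy)-2,6-dibromophenyl]-3-[(trimethylsilyl)oxy]propan-1-ol (C1 epimers) | OC(c1c(Br)cc(OCc2ccccc2)cc1Br)[C@@H](OCc1ccccc1)[C@H](O[Si](C)(C)C)c1ccc(OCc2ccccc2)cc1
F3 | step 8 | (2S,3R)-2-(benzyloxy)-3-[4-(benzyloxy)phenyl]-1-[4-(benzyloxy)-2,6-dibromophenyl]propane-1,3-diol (C1 epimers) | OC(c1c(Br)cc(OCc2ccccc2)cc1Br)[C@@H](OCc1ccccc1)[C@H](O)c1ccc(OCc2ccccc2)cc1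
F4 | step 10 | (2R,3S)-4-(benzylsulfanyl)-3,7-bis(benzyloxy)-2-[4-(benzyloxy)phenyl]-5-bromochromane (2,3-cis; C4 mainly trans to 3-OBn) | C(c1ccccc1)Oc1ccc([C@H]2Oc3cc(OCc4ccccc4)cc(Br)c3C(SCc3ccccc3)[C@H]2OCc2ccccc2)cc1
F5 | step 11 | (2R,3R,4R)-3,7-bis(benzyloxy)-2-[4-(benzyloxy)phenyl]-4-[(2R,3R)-5,7-bis(benzyloxy)-2-[3,4-bis(benzyloxy)phenyl]-3-hydroxychroman-8-yl]chromane | C(c1ccccc1)Oc1ccc([C@H]2Oc3cc(OCc4ccccc4)ccc3[C@H](c3c(OCc4ccccc4)cc(OCc4ccccc4)c4c3O[C@H](c3ccc(OCc5ccccc5)c(OCc5ccccc5)c3)[C@H](O)C4)[C@H]2OCc2ccccc2)cc1
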